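**Assumption:** ring B is written as one enol of the symmetrical 2-acylaminocyclopentane-1,3-dione (both enols are the same compound). The descriptors (4S,5S,6R) are read from the structure as drawn, with the C4 hydroxyl anti to the epoxide.

## Analysis of the target

The target is a manumycin-type epoxyquinol. Its centre is ring A, a cyclohex-2-en-1-one (C1 ketone, C2=C3, C4 tertiary carbinol, C5–C6 cis-fused epoxide). C2 carries the nitrogen of a (2E,4E,6E)-8-methylnona-2,4,6-trienamide, and C4 carries a (1E,3E,5E)-heptatrienyl chain whose C7′ carbonyl is an amide of ring B, a 2-amino-3-hydroxycyclopent-2-enone. There are three contiguous stereocentres, C4 (S), C5 (S) and C6 (R); the epoxide oxygen lies on the ring face opposite to the C4 hydroxyl and on the same face as the C4 triene. This anti arrangement is the harder one, because a carbon nucleophile is expected to add to a 5,6-epoxy ketone anti to the epoxide and so give the syn hydroxy epoxide. Sensitive groups are the two all-E trienamides (light, acid, radicals), the epoxy enone (base, nucleophiles), the C4 hydroxyl, whose alkoxide is placed to open the epoxide from the rear, the C2 enamide, and the acidic vinylogous acid of ring B. The free amine of ring B, a 2-aminocyclopentane-1,3-dione, is an easily oxidised reductone and is best never liberated. The strategy rests on ring B: its atoms N–C=C(OH)–CH2–CH2–C(=O) are those of an N-acyl 5-aminolevulinate whose nitrogen-bearing carbon is bonded to its carboxyl carbon, so one C–C bond closes the ring from an acyclic amino keto ester.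

## Retrosynthetic reasoning

**28 to 27.** The last operation makes no skeletal bond: the C4 hydroxyl is released from the triethylsilyl ether 27. The silyl group is kept to the end because the C4 alkoxide sits anti to the C5–O bond and could open the epoxide from the rear. The forward step only has to cleave Si–O with buffered fluoride.

**27 to 26 and 7.** The C2′–C3′ single bond of the lower triene is cut. It is the sp2–sp2 bond that divides the molecule into two halves of similar size, each with alkenes of fixed geometry: 26 holds ring A with all three stereocentres, 7 holds ring B. The forward reaction is a palladium-catalysed coupling of a vinylstannane with a vinyl bromide under neutral conditions, with retention at both alkenes.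

**7 to 6 (key disconnection).** In ring B the bond between the nitrogen-bearing carbon and the neighbouring carbonyl carbon is cut. This opens the ring to keto ester 6, in which that carbonyl is a methyl ester and all five ring carbons plus the nitrogen are the backbone of 4. Cutting the amide instead would call for the free aminodione. The forward reaction is a base-mediated intramolecular Claisen closure that forms one C–C bond and one ring.

**6 to 3 and 4; 3 to 2 to 1.** The amide bond is cut to acid 3 and amine salt 4. Acid 3 comes from 1 by exchange of the enolate oxygen for bromine and oxidation of the aldehyde 2. The vinyl bromide needed for the coupling is thus in place before ring B is closed.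

**26 to 25 to 23.** The C–Sn bond is removed to give alkyne 25; tin has to come late because it would not survive the iodination. In 25 the C6–O bond of the epoxide is cut, which leads through mesylate 24 to trans-diol 23. Because the diol is trans, a single displacement with inversion at C6 suffices, and the epoxide face is that of the retained C5 oxygen.

**23 to 22 to 21 and 13.** The diol is masked as acetonide 22. The C2–N bond is cut to iodoenone 21 and primary amide 13. Forming this bond while the diol is still protected means no epoxide meets base and copper. 21 comes from 19 by way of 20.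

**19 to 18.** C2=C3 is the only C=C in ring A and is cut by a metathesis transform to diene 18, whose two vinyl groups sit on the C1 carbonyl and on C4.

**18 to 16 to 15 to 14.** In 18 the vinyl group on C4 is removed to give ynone 16 and the vinyl group on C1 is traced to a Weinreb amide. C4 is set by addition to a ketone next to the C5 oxygen, which permits chelate control. 16 comes from diamide 15 by one acetylide addition, and 15 from 14. C5, C6 and their oxygens are those of 14.

**13 to 11 to 10 to 8 and 9.** The upper chain is cut at C4=C5 by a vinylogous phosphonate olefination of 8 with 9, followed by ester hydrolysis and amidation.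

## Alternatives that were turned down

**Alternative 1:** The C1–O and C4–O bonds of ring A are traced to one photooxygenation of a cyclohexadiene, the acetonide A1 of an enzymatically made arene cis-dihydrodiol that already carries the C4 alkyne. In the forward key step a sensitised photooxygenation bridges C1 and C4 of A1 with a peroxide on the face opposite to the dioxolane, closing the 2,3-dioxabicyclo[2.2.2]octene A2. For it: the enzyme fixes the absolute configuration, the cycloaddition fixes C4 relative to C5 and C6 with a dependable facial rule, and on step count to the stereotriad it is stronger than the route chosen here. Against it: A1 depends on fermentation of an alkynyl arene in one enantiomeric series only; the peroxide rearrangement must select the C1 hydrogen; the cis-diol then needs a double inversion at one carbon to become the epoxide, where the trans-diol from 14 needs one displacement; the C2 nitrogen still has to be added; and ring B is not addressed. The chosen strategy accepts a longer ring A sequence from a purchasable chiral-pool ester and spends its one less-proven closure on ring B, where it removes the unstable aminodione from the synthesis.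

**Alternative 2:** The C5–C6 and C6–O bonds are cut together, tracing ring A and the epoxide to the acyclic Z-enone A3, a chloromethyl ketone with a tethered aldehyde. In the forward key step base forms the chloro enolate, which adds to the C5 aldehyde; the alkoxide then displaces chloride to give the 4-alkynyl epoxyquinol silyl ether A4. For it: one operation makes the carbocycle and the cis-fused epoxide, so on bond economy it is stronger. Against it: the quaternary C4 centre of A3 must be made enantioselectively without chiral-pool help; the Z-enone can isomerise under the base; the aldol must choose a face of an aldehyde next to a quaternary carbon whose three substituents are similar in size, so the anti relationship is weakly controlled; only one aldolate can close and Favorskii-type paths compete; the C2 nitrogen is missing. The chosen route fixes the epoxide face by an SN2 displacement on a trans-diol, which does not depend on a diastereoselective aldol, at the price of more steps.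

**Alternative 3:** The C2=C3 alkene of ring A is masked as a norbornene and traced to a Diels–Alder reaction of diene A6 with quinone monoketal A5. In the forward key step, under an enantiopure Lewis acid catalyst, A6 adds endo to one of the two homotopic alkenes of A5 and gives A7 with two new C–C bonds. For it: the materials are cheap and achiral, and the convex face of A7 would direct both the C4 nucleophile and the epoxidation to the same side, which is the chain-syn-to-epoxide arrangement the target needs. On diastereocontrol at C4 it is at least as strong as the chelate-controlled addition used here, and its ring A sequence is probably shorter. Against it: selection between the enantiotopic alkene faces of A5, which binds a Lewis acid through one carbonyl only, is uncertain; unmasking needs strong heating with a strained epoxy ketone present and before any polyene or stannane is installed; the C2 nitrogen must then be added as in the chosen route. The chosen route takes its absolute configuration from 14 without enantioselective catalysis or thermolysis, and in return is longer.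

Key step: step 4

## Route

Step 1
Reactants: 1 glutaconaldehyde potassium salt
Product: 2 (2E,4E)-5-bromopenta-2,4-dienal
Conditions: Ph3PBr2, CH2Cl2, −20 °C → rt
Reagents that add atoms: triphenylphosphine dibromide, BrP(Br)(c1ccccc1)(c1ccccc1)c1ccccc1
Why: Deoxybromination of a vinylogous acid salt by addition–elimination: the enolate oxygen attacks phosphorus, bromide adds to the activated terminus and Ph3P=O leaves; the product should equilibrate to the conjugated E,E-dienal.

Step 2
Reactants: 2 (2E,4E)-5-bromopenta-2,4-dienal
Product: 3 (2E,4E)-5-bromopenta-2,4-dienoic acid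
Conditions: NaClO2, NaH2PO4, 2-methyl-2-butene, t-BuOH/H2O, 0 °C → rt
Reagents that add atoms: sodium chlorite, [Na+].[O-]Cl=O
Why: Pinnick oxidation; chlorous acid oxidises only the aldehyde and the alkene scavenger removes HOCl so that the bromodiene is not chlorinated.

Step 3
Reactants: 3 (2E,4E)-5-bromopenta-2,4-dienoic acid; 4 methyl 5-aminolevulinate hydrochloride
Product: 6 methyl 5-[(2E,4E)-5-bromopenta-2,4-dienamido]-4-oxopentanoate, via acid chloride 5 (not isolated)
Conditions: (COCl)2, DMF (cat.), CH2Cl2, 0 °C → rt, concentrate; then 4, Et3N (2.2 equiv), CH2Cl2, −20 → 0 °C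
Reagents that add atoms: none
Why: Acid chloride formation followed by Schotten–Baumann-type N-acylation; the amine is freed from its salt only in the presence of 5 at low temperature, so acylation should outrun self-condensation of the α-amino ketone to a dihydropyrazine.

Step 4
Reactants: 6 methyl 5-[(2E,4E)-5-bromopenta-2,4-dienamido]-4-oxopentanoate
Product: 7 (2E,4E)-5-bromo-N-(2-hydroxy-5-oxocyclopent-1-en-1-yl)penta-2,4-dienamide
Conditions: KOtBu (2.5 equiv), THF (0.02 M), 0 °C → rt; then 1 M HCl to pH 3
Reagents that add atoms: none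
Why: Intramolecular Claisen (Dieckmann-type) condensation: KOtBu removes the amide N–H and, in equilibrium, a proton of the C5 methylene between nitrogen and the C4 ketone (aminolevulinate numbering); the C5 enolate carbon attacks the C1 ester carbonyl, methoxide leaves, and the 2-acylamino-1,3-dione is deprotonated at once to its vinylogous carboxylate, which makes the closure irreversible. The closest known reaction is the alkoxide-mediated cyclisation of 4-oxoalkanoate esters to 2-substituted cyclopentane-1,3-diones. Ring B closes in the 5-exo-trig mode with the enolate double bond inside the forming ring (enolendo), a strained geometry that is nevertheless the one used in that precedent. No stereocentre is formed. The step needs enolisation toward C5, which is the most acidic carbon; the C3 enolate could only form a three-membered ring and returns by proton exchange. Attack on the ester by the amidate nitrogen (six-membered N-acyl lactam) or by enolate oxygen (enol lactone) is reversible under alkoxide, whereas the carbon closure is drained by deprotonation of the product. The (E)-bromodiene should survive because the amidate, and later the product enolate, make the dienamide a poor acceptor for alkoxide and an (E)-1-bromoalkene has no hydrogen anti to bromine for E2 loss of HBr; low temperature, dilution and limited base support this.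

Step 5
Reactants: 8 (E)-4-methylpent-2-enal; 9 triethyl (E)-4-phosphonobut-2-enoate
Product: 10 ethyl (2E,4E,6E)-8-methylnona-2,4,6-trienoate
Conditions: LiN(SiMe3)2, THF, −78 → 0 °C
Reagents that add atoms: none
Why: Vinylogous Horner–Wadsworth–Emmons olefination; the stabilised phosphonate anion should give the new C4=C5 bond E under thermodynamic control while the two existing E alkenes are untouched.

Step 6
Reactants: 10 ethyl (2E,4E,6E)-8-methylnona-2,4,6-trienoate
Product: 11 (2E,4E,6E)-8-methylnona-2,4,6-trienoic acid
Conditions: LiOH, THF/MeOH/H2O, rt; then 1 M HCl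
Reagents that add atoms: lithium hydroxide, [Li+].[OH-]
Why: Saponification of a conjugated ester with no epimerisable centre; mild hydroxide should leave the triene geometry intact.

Step 7
Reactants: 11 (2E,4E,6E)-8-methylnona-2,4,6-trienoic acid
Product: 13 (2E,4E,6E)-8-methylnona-2,4,6-trienamide, via acyl imidazole 12 (not isolated)
Conditions: CDI, THF, rt; then aq. NH3, 0 °C → rt
Reagents that add atoms: ammonia, N
Why: Carbonyldiimidazole activation with loss of CO2, then aminolysis of the acyl imidazole; neutral conditions that should not touch the polyene.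

Step 8
Reactants: 14 dimethyl 2,3-O-isopropylidene-D-tartrate
Product: 15 (4S,5S)-N4,N5-dimethoxy-N4,N5,2,2-tetramethyl-1,3-dioxolane-4,5-dicarboxamide
Conditions: MeNHOMe·HCl, i-PrMgCl, THF, −20 → 0 °C
Reagents that add atoms: N,O-dimethylhydroxylamine hydrochloride, CNOC.Cl
Why: Aminolysis of both esters by the magnesium amide formed in the flask (Weinreb amide synthesis); the trans-dioxolane is the stable arrangement, so both tartrate stereocentres should be retained.

Step 9
Reactants: 15 (4S,5S)-N4,N5-dimethoxy-N4,N5,2,2-tetramethyl-1,3-dioxolane-4,5-dicarboxamide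
Product: 16 (4S,5S)-N-methoxy-N,2,2-trimethyl-5-[3-(trimethylsilyl)prop-2-ynoyl]-1,3-dioxolane-4-carboxamide
Conditions: LiC≡CSiMe3 (1.05 equiv), THF, −78 °C; then cold 1 M HCl
Reagents that add atoms: lithium (trimethylsilyl)acetylide, [Li]C#C[Si](C)(C)C
Why: Weinreb ketone synthesis; the chelated lithium adduct does not collapse before the quench, and at −78 °C with one equivalent the anionic, bulky adduct should slow attack on the neighbouring amide, so the C2-symmetric diamide is desymmetrised to the mono-ynone (unreacted 15 is recovered).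

Step 10
Reactants: 16 (4S,5S)-N-methoxy-N,2,2-trimethyl-5-[3-(trimethylsilyl)prop-2-ynoyl]-1,3-dioxolane-4-carboxamide
Product: 18 1-[(4S,5S)-5-[(3R)-3-hydroxy-5-(trimethylsilyl)pent-1-en-4-yn-3-yl]-2,2-dimethyl-1,3-dioxolan-4-yl]prop-2-en-1-one, via carbinol amide 17 (not isolated)
Conditions: CH2=CHMgBr (3.5 equiv), THF, −78 °C then 0 °C; inverse quench into cold 1 M HCl
Reagents that add atoms: vinylmagnesium bromide, C=C[Mg]Br
Why: Cram-chelate-controlled Grignard addition, then Weinreb ketone synthesis in the same flask; magnesium bridges the ynone oxygen and the adjacent dioxolane oxygen and vinyl attacks the face of the α-hydrogen, which should set the (R)-carbinol (future C4, hydroxyl threo to the C5 oxygen along the vinyl chain). On warming, a second equivalent converts the Weinreb amide into the vinyl ketone, and the acidic inverse quench keeps the released amine from adding to the enone.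

Step 11
Reactants: 18 1-[(4S,5S)-5-[(3R)-3-hydroxy-5-(trimethylsilyl)pent-1-en-4-yn-3-yl]-2,2-dimethyl-1,3-dioxolan-4-yl]prop-2-en-1-one
Product: 19 (4R,5S,6S)-4-hydroxy-5,6-(isopropylidenedioxy)-4-[(trimethylsilyl)ethynyl]cyclohex-2-en-1-one
Conditions: second-generation Grubbs catalyst (5 mol %), CH2Cl2 (5 mM), 40 °C
Reagents that add atoms: none
Why: Ring-closing metathesis; the catalyst should load on the vinyl group of the tertiary allylic alcohol and close on to the vinyl ketone to give the six-membered enone with loss of ethylene; the silylated alkyne is a poor partner for enyne metathesis and no stereocentre is touched.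

Step 12
Reactants: 19 (4R,5S,6S)-4-hydroxy-5,6-(isopropylidenedioxy)-4-[(trimethylsilyl)ethynyl]cyclohex-2-en-1-one
Product: 20 (4R,5S,6S)-4-hydroxy-2-iodo-5,6-(isopropylidenedioxy)-4-[(trimethylsilyl)ethynyl]cyclohex-2-en-1-one
Conditions: I2, pyridine, CH2Cl2, 0 °C → rt
Reagents that add atoms: iodine, II
Why: α-Iodination of an enone by pyridine addition, iodination of the enolate and elimination (Baylis–Hillman-type mechanism); the reaction is established for 4,4-disubstituted cyclohexenones and C2 is the only enone α-position.

Step 13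
Reactants: 20 (4R,5S,6S)-4-hydroxy-2-iodo-5,6-(isopropylidenedioxy)-4-[(trimethylsilyl)ethynyl]cyclohex-2-en-1-one
Product: 21 (4R,5S,6S)-2-iodo-5,6-(isopropylidenedioxy)-4-(triethylsilyloxy)-4-[(trimethylsilyl)ethynyl]cyclohex-2-en-1-one
Conditions: Et3SiOTf, 2,6-lutidine, CH2Cl2, −78 → 0 °C
Reagents that add atoms: triethylsilyl trifluoromethanesulfonate, CC[Si](CC)(CC)OS(=O)(=O)C(F)(F)F
Why: Silylation of a hindered tertiary alcohol with a silyl triflate; the ether blocks the alkoxide that could later open the epoxide from the rear (Payne rearrangement) and can be removed at the end without base.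

Step 14
Reactants: 21 (4R,5S,6S)-2-iodo-5,6-(isopropylidenedioxy)-4-(triethylsilyloxy)-4-[(trimethylsilyl)ethynyl]cyclohex-2-en-1-one; 13 (2E,4E,6E)-8-methylnona-2,4,6-trienamide
Product: 22 (4R,5S,6S)-5,6-(isopropylidenedioxy)-2-[(2E,4E,6E)-8-methylnona-2,4,6-trienamido]-4-(triethylsilyloxy)-4-[(trimethylsilyl)ethynyl]cyclohex-2-en-1-one
Conditions: CuI (20 mol %), MeNHCH2CH2NHMe (40 mol %), Cs2CO3, THF, 60 °C, dark
Reagents that add atoms: none
Why: Goldberg-type copper-catalysed amidation of a vinyl iodide; the diamine complex of monovalent copper forms the amidate of 13, inserts into the C2–I bond and releases the enamide with the double bond in place; the diol is still an acetonide, so no epoxide is exposed to base and copper.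

Step 15
Reactants: 22 (4R,5S,6S)-5,6-(isopropylidenedioxy)-2-[(2E,4E,6E)-8-methylnona-2,4,6-trienamido]-4-(triethylsilyloxy)-4-[(trimethylsilyl)ethynyl]cyclohex-2-en-1-one
Product: 23 (4R,5S,6S)-5,6-dihydroxy-2-[(2E,4E,6E)-8-methylnona-2,4,6-trienamido]-4-(triethylsilyloxy)-4-[(trimethylsilyl)ethynyl]cyclohex-2-en-1-one
Conditions: BiCl3 (10 mol %), MeCN/H2O, rt
Reagents that add atoms: none
Why: Lewis-acid-catalysed acetal hydrolysis; the trans-fused dioxolane on ring A is strained and should open under conditions mild enough to spare the hindered tertiary silyl ether, the C-silyl group and the enamide.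

Step 16
Reactants: 23 (4R,5S,6S)-5,6-dihydroxy-2-[(2E,4E,6E)-8-methylnona-2,4,6-trienamido]-4-(triethylsilyloxy)-4-[(trimethylsilyl)ethynyl]cyclohex-2-en-1-one
Product: 25 (4R,5S,6R)-5,6-epoxy-4-ethynyl-2-[(2E,4E,6E)-8-methylnona-2,4,6-trienamido]-4-(triethylsilyloxy)cyclohex-2-en-1-one, via C6 mesylate 24 (not isolated)
Conditions: MsCl (1.1 equiv), Et3N, CH2Cl2, −40 °C; then K2CO3, MeOH, 0 °C → rt
Reagents that add atoms: none
Why: Selective sulfonylation, then intramolecular Williamson (SN2) epoxide closure; the C6 hydroxyl beside the flat C1 carbonyl is far more accessible than the C5 hydroxyl beside the quaternary C4 and should be mesylated. Carbonate in methanol then lets the C5 oxygen displace the C6 mesylate with inversion through the diaxial conformer, which puts the epoxide oxygen on the face of the retained C5 oxygen, anti to the C4 silyloxy group (C6 becomes R); the same medium cleaves the alkynyl C–Si bond.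

Step 17
Reactants: 25 (4R,5S,6R)-5,6-epoxy-4-ethynyl-2-[(2E,4E,6E)-8-methylnona-2,4,6-trienamido]-4-(triethylsilyloxy)cyclohex-2-en-1-one
Product: 26 (4R,5S,6R)-5,6-epoxy-2-[(2E,4E,6E)-8-methylnona-2,4,6-trienamido]-4-[(E)-2-(tributylstannyl)ethenyl]-4-(triethylsilyloxy)cyclohex-2-en-1-one
Conditions: Bu3SnH (1.2 equiv, slow addition), Pd(PPh3)2Cl2 (3 mol %), THF, 0 °C
Reagents that add atoms: tributyltin hydride, CCCC[SnH](CCCC)CCCC
Why: Palladium-catalysed syn-hydrostannation of a terminal alkyne; the fully substituted propargylic carbon should send tin to the terminal carbon and give the (E)-vinylstannane, and slow addition at 0 °C keeps the hydride concentration low so that enone and epoxy ketone are not reduced.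

Step 18
Reactants: 26 (4R,5S,6R)-5,6-epoxy-2-[(2E,4E,6E)-8-methylnona-2,4,6-trienamido]-4-[(E)-2-(tributylstannyl)ethenyl]-4-(triethylsilyloxy)cyclohex-2-en-1-one; 7 (2E,4E)-5-bromo-N-(2-hydroxy-5-oxocyclopent-1-en-1-yl)penta-2,4-dienamide
Product: 27 (4S,5S,6R)-5,6-epoxy-4-[(1E,3E,5E)-7-[(2-hydroxy-5-oxocyclopent-1-en-1-yl)amino]-7-oxohepta-1,3,5-trien-1-yl]-2-[(2E,4E,6E)-8-methylnona-2,4,6-trienamido]-4-(triethylsilyloxy)cyclohex-2-en-1-one
Conditions: Pd(MeCN)2Cl2 (10 mol %), DMF, rt, dark
Reagents that add atoms: none
Why: Stille coupling; zerovalent palladium formed in the flask inserts into the C–Br bond of 7, tin-to-palladium transfer and reductive elimination join the two sp2 carbons with retention of both E geometries; phosphine-free conditions at room temperature should tolerate the free enol, the epoxide and the amides.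

Step 19
Reactants: 27 (4S,5S,6R)-5,6-epoxy-4-[(1E,3E,5E)-7-[(2-hydroxy-5-oxocyclopent-1-en-1-yl)amino]-7-oxohepta-1,3,5-trien-1-yl]-2-[(2E,4E,6E)-8-methylnona-2,4,6-trienamido]-4-(triethylsilyloxy)cyclohex-2-en-1-one
Product: 28 (4S,5S,6R)-5,6-epoxy-4-hydroxy-4-[(1E,3E,5E)-7-[(2-hydroxy-5-oxocyclopent-1-en-1-yl)amino]-7-oxohepta-1,3,5-trien-1-yl]-2-[(2E,4E,6E)-8-methylnona-2,4,6-trienamido]cyclohex-2-en-1-one
Conditions: HF·pyridine, pyridine, THF, 0 °C → rt
Reagents that add atoms: none
Why: Fluoride cleavage of the tertiary triethylsilyl ether under buffered, non-basic conditions, so that no free alkoxide can open the epoxide and the polyenes, enamide and vinylogous acid are left alone.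

## Compound list

1 | glutaconaldehyde potassium salt | [K+].[O-]/C=C/C=C/C=O | starting material
2 | (2E,4E)-5-bromopenta-2,4-dienal | O=C/C=C/C=C/Br | intermediate
3 | (2E,4E)-5-bromopenta-2,4-dienoic acid | OC(=O)/C=C/C=C/Br | intermediate
4 | methyl 5-aminolevulinate hydrochloride | COC(=O)CCC(=O)CN.Cl | starting material
5 | (2E,4E)-5-bromopenta-2,4-dienoyl chloride | ClC(=O)/C=C/C=C/Br | intermediate
6 | methyl 5-[(2E,4E)-5-bromopenta-2,4-dienamido]-4-oxopentanoate | COC(=O)CCC(=O)CNC(=O)/C=C/C=C/Br | intermediate
7 | (2E,4E)-5-bromo-N-(2-hydroxy-5-oxocyclopent-1-en-1-yl)penta-2,4-dienamide | O=C(/C=C/C=C/Br)NC1=C(O)CCC1=O | intermediate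
8 | (E)-4-methylpent-2-enal | CC(C)/C=C/C=O | starting material
9 | triethyl (E)-4-phosphonobut-2-enoate | CCOC(=O)/C=C/CP(=O)(OCC)OCC | starting material
10 | ethyl (2E,4E,6E)-8-methylnona-2,4,6-trienoate | CCOC(=O)/C=C/C=C/C=C/C(C)C | intermediate
11 | (2E,4E,6E)-8-methylnona-2,4,6-trienoic acid | OC(=O)/C=C/C=C/C=C/C(C)C | intermediate
12 | (2E,4E,6E)-1-(imidazol-1-yl)-8-methylnona-2,4,6-trien-1-one | O=C(/C=C/C=C/C=C/C(C)C)n1ccnc1 | intermediate
13 | (2E,4E,6E)-8-methylnona-2,4,6-trienamide | NC(=O)/C=C/C=C/C=C/C(C)C | intermediate
14 | dimethyl 2,3-O-isopropylidene-D-tartrate | COC(=O)[C@H]1OC(C)(C)O[C@@H]1C(=O)OC | starting material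
15 | (4S,5S)-N4,N5-dimethoxy-N4,N5,2,2-tetramethyl-1,3-dioxolane-4,5-dicarboxamide | CON(C)C(=O)[C@H]1OC(C)(C)O[C@@H]1C(=O)N(C)OC | intermediate
16 | (4S,5S)-N-methoxy-N,2,2-trimethyl-5-[3-(trimethylsilyl)prop-2-ynoyl]-1,3-dioxolane-4-carboxamide | C[Si](C)(C)C#CC(=O)[C@H]1OC(C)(C)O[C@@H]1C(=O)N(C)OC | intermediate
17 | (4S,5S)-5-[(3R)-3-hydroxy-5-(trimethylsilyl)pent-1-en-4-yn-3-yl]-N-methoxy-N,2,2-trimethyl-1,3-dioxolane-4-carboxamide (present as its bromomagnesium alkoxide) | C[Si](C)(C)C#C[C@](O)(C=C)[C@H]1OC(C)(C)O[C@@H]1C(=O)N(C)OC | intermediate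
18 | 1-[(4S,5S)-5-[(3R)-3-hydroxy-5-(trimethylsilyl)pent-1-en-4-yn-3-yl]-2,2-dimethyl-1,3-dioxolan-4-yl]prop-2-en-1-one | C[Si](C)(C)C#C[C@](O)(C=C)[C@H]1OC(C)(C)O[C@@H]1C(=O)C=C | intermediate
19 | (4R,5S,6S)-4-hydroxy-5,6-(isopropylidenedioxy)-4-[(trimethylsilyl)ethynyl]cyclohex-2-en-1-one | O=C1C=C[C@@](O)(C#C[Si](C)(C)C)[C@H]2OC(C)(C)O[C@H]12 | intermediate
20 | (4R,5S,6S)-4-hydroxy-2-iodo-5,6-(isopropylidenedioxy)-4-[(trimethylsilyl)ethynyl]cyclohex-2-en-1-one | O=C1C(I)=C[C@@](O)(C#C[Si](C)(C)C)[C@H]2OC(C)(C)O[C@H]12 | intermediate
21 | (4R,5S,6S)-2-iodo-5,6-(isopropylidenedioxy)-4-(triethylsilyloxy)-4-[(trimethylsilyl)ethynyl]cyclohex-2-en-1-one | O=C1C(I)=C[C@@](O[Si](CC)(CC)CC)(C#C[Si](C)(C)C)[C@H]2OC(C)(C)O[C@H]12 | intermediate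
22 | (4R,5S,6S)-5,6-(isopropylidenedioxy)-2-[(2E,4E,6E)-8-methylnona-2,4,6-trienamido]-4-(triethylsilyloxy)-4-[(trimethylsilyl)ethynyl]cyclohex-2-en-1-one | CC(C)/C=C/C=C/C=C/C(=O)NC1=C[C@@](O[Si](CC)(CC)CC)(C#C[Si](C)(C)C)[C@H]2OC(C)(C)O[C@@H]2C1=O | intermediate
23 | (4R,5S,6S)-5,6-dihydroxy-2-[(2E,4E,6E)-8-methylnona-2,4,6-trienamido]-4-(triethylsilyloxy)-4-[(trimethylsilyl)ethynyl]cyclohex-2-en-1-one | CC(C)/C=C/C=C/C=C/C(=O)NC1=C[C@@](O[Si](CC)(CC)CC)(C#C[Si](C)(C)C)[C@@H](O)[C@H](O)C1=O | intermediate
24 | (4R,5S,6S)-5-hydroxy-6-(methanesulfonyloxy)-2-[(2E,4E,6E)-8-methylnona-2,4,6-trienamido]-4-(triethylsilyloxy)-4-[(trimethylsilyl)ethynyl]cyclohex-2-en-1-one | CC(C)/C=C/C=C/C=C/C(=O)NC1=C[C@@](O[Si](CC)(CC)CC)(C#C[Si](C)(C)C)[C@@H](O)[C@H](OS(C)(=O)=O)C1=O | intermediate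
25 | (4R,5S,6R)-5,6-epoxy-4-ethynyl-2-[(2E,4E,6E)-8-methylnona-2,4,6-trienamido]-4-(triethylsilyloxy)cyclohex-2-en-1-one | CC(C)/C=C/C=C/C=C/C(=O)NC1=C[C@@](O[Si](CC)(CC)CC)(C#C)[C@H]2O[C@H]2C1=O | intermediate
26 | (4R,5S,6R)-5,6-epoxy-2-[(2E,4E,6E)-8-methylnona-2,4,6-trienamido]-4-[(E)-2-(tributylstannyl)ethenyl]-4-(triethylsilyloxy)cyclohex-2-en-1-one | CC(C)/C=C/C=C/C=C/C(=O)NC1=C[C@@](O[Si](CC)(CC)CC)(/C=C/[Sn](CCCC)(CCCC)CCCC)[C@H]2O[C@H]2C1=O | intermediate
27 | (4S,5S,6R)-5,6-epoxy-4-[(1E,3E,5E)-7-[(2-hydroxy-5-oxocyclopent-1-en-1-yl)amino]-7-oxohepta-1,3,5-trien-1-yl]-2-[(2E,4E,6E)-8-methylnona-2,4,6-trienamido]-4-(triethylsilyloxy)cyclohex-2-en-1-one | CC(C)/C=C/C=C/C=C/C(=O)NC1=C[C@@](O[Si](CC)(CC)CC)(/C=C/C=C/C=C/C(=O)NC2=C(O)CCC2=O)[C@H]2O[C@H]2C1=O | intermediate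
28 | (4S,5S,6R)-5,6-epoxy-4-hydroxy-4-[(1E,3E,5E)-7-[(2-hydroxy-5-oxocyclopent-1-en-1-yl)amino]-7-oxohepta-1,3,5-trien-1-yl]-2-[(2E,4E,6E)-8-methylnona-2,4,6-trienamido]cyclohex-2-en-1-one | CC(C)/C=C/C=C/C=C/C(=O)NC1=C[C@@](O)(/C=C/C=C/C=C/C(=O)NC2=C(O)CCC2=O)[C@H]2O[C@H]2C1=O | target

## Step count and least certain steps

Total step count: 19. Longest linear sequence: 12 steps (steps 8 to 19, from 14).

**Step 4 (key step).** The enolendo closure may be slow enough for other processes to take over: acyl transfer through the six-membered N-acyl lactam, substitution or elimination of the vinylic bromide by alkoxide, or intermolecular condensation. The fallback sets out from acid chloride 5 and comes back at 7. Cyclopentane-1,3-dione is coupled with benzenediazonium chloride to 2-(2-phenylhydrazinylidene)cyclopentane-1,3-dione F1. Hydrogenolysis of the N–N bond (H2, Pd/C, ethanolic HCl) gives 2-amino-3-hydroxycyclopent-2-en-1-one hydrochloride F2. F2 is N-acylated with 5 (Et3N, CH2Cl2, then brief LiOH to cleave any enol ester) to give 7.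

**Step 10.** Facial selectivity may be poor if the open Felkin–Anh mode competes with the magnesium chelate, and the amide may be attacked before the ketone is consumed. The fallback sets out from 15 and comes back at 17 by exchanging the order of the two nucleophiles. One equivalent of vinylmagnesium bromide at −78 °C (acidic quench) gives (4S,5S)-5-acryloyl-N-methoxy-N,2,2-trimethyl-1,3-dioxolane-4-carboxamide F3. LiC≡CSiMe3 premixed with CeCl3 is then added to F3 at −78 °C under non-chelating conditions. With the acetylide as the nucleophile, the Felkin–Anh mode leads to the same (R)-carbinol 17, which continues with vinylmagnesium bromide at 0 °C as in step 10.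

**Step 11.** Ring closure may be slow because one alkene is an electron-poor vinyl ketone and the product is trans-fused to the dioxolane; oligomerisation by cross-metathesis would then compete. The fallback sets out from 17 (isolated when 1.2 equivalents of the Grignard reagent are used at −78 °C) and comes back at 19. i-Bu2AlH reduces the Weinreb amide to (4S,5S)-5-[(3R)-3-hydroxy-5-(trimethylsilyl)pent-1-en-4-yn-3-yl]-2,2-dimethyl-1,3-dioxolane-4-carbaldehyde F4. Vinylmagnesium bromide gives the bis-allylic alcohol F5 as a mixture of C1 epimers. Metathesis between its two electron-rich alkenes gives cyclohexenediol F6. MnO2 oxidises only the secondary allylic alcohol, so both epimers converge on 19.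

**Step 14.** The copper-catalysed coupling may stall, the iodide may be reduced, or the alkynyl silyl group may be lost under carbonate and the alkyne then couple through a copper acetylide. The fallback sets out from 19 and comes back at 22 without a metal-catalysed C–N coupling. Et3SiOTf/2,6-lutidine gives the silyl ether F7. Nucleophilic epoxidation of the enone (t-BuOOH, DBU) gives the 2,3-epoxy ketone F8. NaN3 opens it at C2, and loss of water (MsCl, Et3N) gives the 2-azido enone F9. A Staudinger reaction (PMe3) and acylation of the aza-ylide with (2E,4E,6E)-8-methylnona-2,4,6-trienoyl chloride F10 (from 11 and oxalyl chloride), followed by aqueous work-up, gives 22.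

**Step 16.** Sulfonylation may occur at the wrong hydroxyl (which would lead to the syn epoxide), C6 may epimerise at the α-sulfonyloxy ketone stage, or the base may be consumed in side reactions. The fallback sets out from 23 and comes back at 25. Mitsunobu-type cyclodehydration (PPh3, DIAD, THF) is used: the two oxyphosphonium betaines interconvert through the dioxaphosphorane, so the outcome is decided by the displacement step, which is fast at the carbonyl-activated C6 and very slow at C5 beside the quaternary carbon. This gives the silylalkynyl epoxide F11, and K2CO3/MeOH then removes the C-silyl group to give 25.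

**Step 17.** Palladium hydride may reduce the enone or cleave the epoxy ketone faster than expected. The fallback sets out from 23 and comes back at 26, placing tin before the epoxide exists. K2CO3/MeOH gives the terminal alkyne diol F12. Hydrostannation as in step 17 gives the stannyl diol F13. Mesylation at C6 gives F14, and closure with K2CO3/MeOH gives 26.

## Further compounds

F1 | step 4 | 2-(2-phenylhydrazinylidene)cyclopentane-1,3-dione | O=C1CCC(=O)C1=NNc1ccccc1
F2 | step 4 | 2-amino-3-hydroxycyclopent-2-en-1-one hydrochloride | NC1=C(O)CCC1=O.Cl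
F3 | step 10 | (4S,5S)-5-acryloyl-N-methoxy-N,2,2-trimethyl-1,3-dioxolane-4-carboxamide | C=CC(=O)[C@H]1OC(C)(C)O[C@@H]1C(=O)N(C)OC
F4 | step 11 | (4S,5S)-5-[(3R)-3-hydroxy-5-(trimethylsilyl)pent-1-en-4-yn-3-yl]-2,2-dimethyl-1,3-dioxolane-4-carbaldehyde | C[Si](C)(C)C#C[C@](O)(C=C)[C@H]1OC(C)(C)O[C@@H]1C=O
F5 | step 11 | 1-[(4R,5S)-5-[(3R)-3-hydroxy-5-(trimethylsilyl)pent-1-en-4-yn-3-yl]-2,2-dimethyl-1,3-dioxolan-4-yl]prop-2-en-1-ol (both carbinol epimers) | C[Si](C)(C)C#C[C@](O)(C=C)[C@H]1OC(C)(C)O[C@@H]1C(O)C=C
F6 | step 11 | 5,6-(isopropylidenedioxy)-4-[(trimethylsilyl)ethynyl]cyclohex-2-ene-1,4-diol (C4, C5, C6 as in 19; both C1 epimers) | OC1C=C[C@@](O)(C#C[Si](C)(C)C)[C@H]2OC(C)(C)O[C@H]12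
F7 | step 14 | 5,6-(isopropylidenedioxy)-4-(triethylsilyloxy)-4-[(trimethylsilyl)ethynyl]cyclohex-2-en-1-one (C4, C5, C6 as in 19) | O=C1C=C[C@@](O[Si](CC)(CC)CC)(C#C[Si](C)(C)C)[C@H]2OC(C)(C)O[C@H]12
F8 | step 14 | 2,3-epoxy-5,6-(isopropylidenedioxy)-4-(triethylsilyloxy)-4-[(trimethylsilyl)ethynyl]cyclohexan-1-one (either epoxide face; C4, C5, C6 as in 19) | O=C1C3OC3[C@@](O[Si](CC)(CC)CC)(C#C[Si](C)(C)C)[C@H]2OC(C)(C)O[C@H]12
F9 | step 14 | 2-azido-5,6-(isopropylidenedioxy)-4-(triethylsilyloxy)-4-[(trimethylsilyl)ethynyl]cyclohex-2-en-1-one (C4, C5, C6 as in 22) | [N-]=[N+]=NC1=C[C@@](O[Si](CC)(CC)CC)(C#C[Si](C)(C)C)[C@H]2OC(C)(C)O[C@@H]2C1=O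
F10 | step 14 | (2E,4E,6E)-8-methylnona-2,4,6-trienoyl chloride | ClC(=O)/C=C/C=C/C=C/C(C)C
F11 | step 16 | (4R,5S,6R)-5,6-epoxy-2-[(2E,4E,6E)-8-methylnona-2,4,6-trienamido]-4-(triethylsilyloxy)-4-[(trimethylsilyl)ethynyl]cyclohex-2-en-1-one | CC(C)/C=C/C=C/C=C/C(=O)NC1=C[C@@](O[Si](CC)(CC)CC)(C#C[Si](C)(C)C)[C@H]2O[C@H]2C1=O
F12 | step 17 | (4R,5S,6S)-4-ethynyl-5,6-dihydroxy-2-[(2E,4E,6E)-8-methylnona-2,4,6-trienamido]-4-(triethylsilyloxy)cyclohex-2-en-1-one | CC(C)/C=C/C=C/C=C/C(=O)NC1=C[C@@](O[Si](CC)(CC)CC)(C#C)[C@@H](O)[C@H](O)C1=O
F13 | step 17 | (4R,5S,6S)-5,6-dihydroxy-2-[(2E,4E,6E)-8-methylnona-2,4,6-trienamido]-4-[(E)-2-(tributylstannyl)ethenyl]-4-(triethylsilyloxy)cyclohex-2-en-1-one | CC(C)/C=C/C=C/C=C/C(=O)NC1=C[C@@](O[Si](CC)(CC)CC)(/C=C/[Sn](CCCC)(CCCC)CCCC)[C@@H](O)[C@H](O)C1=O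
F14 | step 17 | (4R,5S,6S)-5-hydroxy-6-(methanesulfonyloxy)-2-[(2E,4E,6E)-8-methylnona-2,4,6-trienamido]-4-[(E)-2-(tributylstannyl)ethenyl]-4-(triethylsilyloxy)cyclohex-2-en-1-one | CC(C)/C=C/C=C/C=C/C(=O)NC1=C[C@@](O[Si](CC)(CC)CC)(/C=C/[Sn](CCCC)(CCCC)CCCC)[C@@H](O)[C@H](OS(C)(=O)=O)C1=O
A1 | alternative 1 | acetonide of the cis-dihydrodiol of [(triisopropylsilyl)ethynyl]benzene, 2,2-dimethyl-4-[(triisopropylsilyl)ethynyl]-3a,7a-dihydro-1,3-benzodioxole | CC(C)[Si](C(C)C)(C(C)C)C#CC1=CC=C[C@@H]2OC(C)(C)O[C@H]12
A2 | alternative 1 | 7,8-(isopropylidenedioxy)-1-[(triisopropylsilyl)ethynyl]-2,3-dioxabicyclo[2.2.2]oct-5-ene (peroxide bridge anti to the dioxolane) | C1=C[C@]2(C#C[Si](C(C)C)(C(C)C)C(C)C)OO[C@H]1[C@@H]1OC(C)(C)O[C@H]21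
A3 | alternative 2 | (Z)-6-chloro-5-oxo-2-(triethylsilyloxy)-2-[(triisopropylsilyl)ethynyl]hex-3-enal | ClCC(=O)/C=C\[C@@](O[Si](CC)(CC)CC)(C#C[Si](C(C)C)(C(C)C)C(C)C)C=O
A4 | alternative 2 | 5,6-epoxy-4-(triethylsilyloxy)-4-[(triisopropylsilyl)ethynyl]cyclohex-2-en-1-one (silyloxy group anti to the epoxide) | O=C1C=C[C@@](O[Si](CC)(CC)CC)(C#C[Si](C(C)C)(C(C)C)C(C)C)[C@H]2O[C@H]21
A5 | alternative 3 | 4,4-dimethoxycyclohexa-2,5-dien-1-one | COC1(OC)C=CC(=O)C=C1
A6 | alternative 3 | cyclopenta-1,3-diene | C1=CCC=C1
A7 | alternative 3 | endo-4,4-dimethoxy-4a,5,8,8a-tetrahydro-5,8-methanonaphthalen-1(4H)-one | COC1(OC)C=CC(=O)[C@H]2[C@H]3C=C[C@H](C3)[C@@H]12
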